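**Plan**
Retrosynthesis: cut C2–C3 of ring C first, then the two carboxyl helpers on C3, the O1–C2 benzyl ether bond, the C4=C3 alkylidene bond, the C6 1,1‑dimethylallyl group (back to a C7 prenyl ether) and the two ring B prenyl groups.
Forward: ring B is built as a 2,3‑diprenyl catechol benzyl alcohol and joined to the ring A salicylaldehyde by Mitsunobu etherification. An aromatic Claisen rearrangement then sets the 1,1‑dimethylallyl group, a Knoevenagel condensation installs the acceptor, and ring C closes last.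
Enabling feature: the O1–C2H2–ring B unit is a para‑oxygenated (C4'–O) benzyl ether, so C2–H is hydridic, and it lies 1,5 to C4 (H–C2–O1–C8a–C4a–C4), the β‑carbon of an alkylidene malonate on ring A.
One internal redox event (1,5‑hydride shift, then C3→C2 closure) reduces C4 to CH2, forms C2–C3 and sets C2, the only stereocentre, under a chiral scandium catalyst.
Helpers: the malonate esters on C3 (removed by palladium deallylation/decarboxylation, then Barton decarboxylation), the C7 acetate (keeps the acceptor electrophilic) and the TBS ethers on ring B.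

Key step: step 12

The pybox ligand enantiomer is chosen to give the C2 arrangement of the target.
Abbreviations: TBS = tert‑butyldimethylsilyl; prenyl = 3‑methylbut‑2‑enyl; ArB = 4,5‑bis(tert‑butyldimethylsilyloxy)‑2,3‑bis(3‑methylbut‑2‑enyl)phenyl.

**Step 1**
Reactants: 1 2‑bromo‑4,5‑dihydroxybenzaldehyde
Product: 2 4‑(allyloxy)‑2‑bromo‑5‑hydroxybenzaldehyde
Conditions: allyl bromide (1.05 equiv), NaHCO3, NaI (cat.), DMF, 40 °C
Reagents that add atoms: allyl bromide, C=CCBr
Why: The 4‑OH para to the formyl group is the more acidic phenol, so a weak base should alkylate it selectively (Williamson etherification, as known for protocatechualdehyde).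

**Step 2**
Reactants: 2 4‑(allyloxy)‑2‑bromo‑5‑hydroxybenzaldehyde
Product: 3 3‑allyl‑2‑bromo‑4,5‑dihydroxybenzaldehyde
Conditions: PhNEt2, 190 °C, argon
Reagents that add atoms: none
Why: Aromatic Claisen rearrangement should deliver the allyl group to C3, the only free ortho position of the allyloxy group, the para position being blocked by the formyl‑bearing carbon.

**Step 3**
Reactants: 3 3‑allyl‑2‑bromo‑4,5‑dihydroxybenzaldehyde
Product: 4 3‑allyl‑2‑bromo‑4,5‑bis(tert‑butyldimethylsilyloxy)benzaldehyde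
Conditions: TBSCl (2.5 equiv), imidazole, DMF, rt to 40 °C
Reagents that add atoms: tert‑butyldimethylsilyl chloride, CC(C)(C)[Si](C)(C)Cl
Why: Standard silylation of both phenols gives electron‑donating, base‑ and heat‑tolerant protection that keeps ring B a good hydride donor later.

**Step 4**
Reactants: 4 3‑allyl‑2‑bromo‑4,5‑bis(tert‑butyldimethylsilyloxy)benzaldehyde
Product: 5 2‑bromo‑4,5‑bis(tert‑butyldimethylsilyloxy)‑3‑(3‑methylbut‑2‑enyl)benzaldehyde
Conditions: second‑generation Grubbs catalyst RuCl2(=CHPh)(PCy3)(H2IMes) (5 mol %), 2‑methyl‑2‑butene/CH2Cl2, 40 °C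
Reagents that add atoms: 2‑methyl‑2‑butene, CC=C(C)C
Why: Olefin cross‑metathesis with excess 2‑methyl‑2‑butene should convert the single allyl group into a prenyl group; done before the second prenyl group is present, no ring‑closing partner exists.

**Step 5**
Reactants: 5 2‑bromo‑4,5‑bis(tert‑butyldimethylsilyloxy)‑3‑(3‑methylbut‑2‑enyl)benzaldehyde
Product: 6 4,5‑bis(tert‑butyldimethylsilyloxy)‑2,3‑bis(3‑methylbut‑2‑enyl)benzaldehyde
Conditions: tributyl(3‑methylbut‑2‑enyl)stannane, Pd(PPh3)4 (10 mol %), DMF, 100 °C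
Reagents that add atoms: tributyl(3‑methylbut‑2‑enyl)stannane, CCCC[Sn](CCCC)(CCCC)CC=C(C)C
Why: Stille coupling under neutral conditions should place the linear prenyl group on the bromide carbon, oxidative addition being helped by the ortho formyl group, and leaves the aryl silyl ethers intact.

**Step 6**
Reactants: 6 4,5‑bis(tert‑butyldimethylsilyloxy)‑2,3‑bis(3‑methylbut‑2‑enyl)benzaldehyde
Product: 7 [4,5‑bis(tert‑butyldimethylsilyloxy)‑2,3‑bis(3‑methylbut‑2‑enyl)phenyl]methanol
Conditions: NaBH4, MeOH/THF, 0 °C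
Reagents that add atoms: none
Why: Borohydride reduction of the aryl aldehyde gives the benzyl alcohol whose CH2 becomes C2 of the flavan.

**Step 7**
Reactants: 8 2,4‑dihydroxybenzaldehyde
Product: 9 2‑hydroxy‑4‑(3‑methylbut‑2‑enyloxy)benzaldehyde
Conditions: prenyl bromide (1.05 equiv), K2CO3, acetone, rt to reflux
Reagents that add atoms: prenyl bromide, CC(C)=CCBr
Why: The 2‑OH is hydrogen‑bonded to the formyl group and unreactive, so Williamson etherification should occur at the 4‑OH only.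

**Step 8**
Reactants: 7 [4,5‑bis(tert‑butyldimethylsilyloxy)‑2,3‑bis(3‑methylbut‑2‑enyl)phenyl]methanol; 9 2‑hydroxy‑4‑(3‑methylbut‑2‑enyloxy)benzaldehyde
Product: 10 2‑(ArB‑methoxy)‑4‑(3‑methylbut‑2‑enyloxy)benzaldehyde
Conditions: PPh3, DIAD, THF, 0 °C to rt
Reagents that add atoms: none
Why: Mitsunobu etherification of the acidic salicylaldehyde phenol with the primary benzylic alcohol forms the O1–C2 bond under neutral conditions that spare the aryl silyl ethers.

**Step 9**
Reactants: 10 2‑(ArB‑methoxy)‑4‑(3‑methylbut‑2‑enyloxy)benzaldehyde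
Product: 11 2‑(ArB‑methoxy)‑4‑hydroxy‑5‑(2‑methylbut‑3‑en‑2‑yl)benzaldehyde
Conditions: PhNEt2, 190 °C, argon, sealed vessel
Reagents that add atoms: none
Why: Aromatic Claisen rearrangement of the aryl prenyl ether should give the 1,1‑dimethylallyl group at C5, the less hindered ortho site, because C3 lies between two oxygen substituents and the etherified 2‑oxygen no longer directs toward C3 by hydrogen‑bond fixation.

**Step 10**
Reactants: 11 2‑(ArB‑methoxy)‑4‑hydroxy‑5‑(2‑methylbut‑3‑en‑2‑yl)benzaldehyde; 12 diallyl malonate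
Product: 13 diallyl 2‑{[2‑(ArB‑methoxy)‑4‑hydroxy‑5‑(2‑methylbut‑3‑en‑2‑yl)phenyl]methylidene}malonate
Conditions: piperidine (0.2 equiv), AcOH (0.2 equiv), toluene, reflux, Dean–Stark
Reagents that add atoms: none
Why: Knoevenagel condensation installs the hydride acceptor, with C4 as its β‑carbon and the future C3 carrying two allyl esters that can be removed later without base.

**Step 11**
Reactants: 13 diallyl 2‑{[2‑(ArB‑methoxy)‑4‑hydroxy‑5‑(2‑methylbut‑3‑en‑2‑yl)phenyl]methylidene}malonate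
Product: 14 diallyl 2‑{[4‑acetoxy‑2‑(ArB‑methoxy)‑5‑(2‑methylbut‑3‑en‑2‑yl)phenyl]methylidene}malonate
Conditions: Ac2O, pyridine, DMAP (cat.), CH2Cl2, 0 °C to rt
Reagents that add atoms: acetic anhydride, CC(=O)OC(C)=O
Why: Acetylation turns the para oxygen of ring A from a donor into a weak acceptor, which should restore the electrophilicity of the alkylidene malonate for the hydride shift.

**Step 12**
Reactants: 14 diallyl 2‑{[4‑acetoxy‑2‑(ArB‑methoxy)‑5‑(2‑methylbut‑3‑en‑2‑yl)phenyl]methylidene}malonate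
Product: 16 diallyl (2R)‑7‑acetoxy‑2‑ArB‑6‑(2‑methylbut‑3‑en‑2‑yl)chromane‑3,3‑dicarboxylate, via oxocarbenium malonate zwitterion 15 (not isolated)
Conditions: Sc(OTf)3 (10 mol %), 2,6‑bis(4‑phenyl‑4,5‑dihydrooxazol‑2‑yl)pyridine (12 mol %, using the enantiomer that gives the (2R) product), 4 Å MS, ClCH2CH2Cl, 40 °C
Reagents that add atoms: none
Why: Proposed new method: the scandium‑chelated alkylidene malonate should accept a hydride from C2–H through a six‑membered suprafacial 1,5‑shift (H–C2–O1–C8a–C4a–C4), which turns C4 into CH2 and leaves an aryloxy‑ and aryl‑stabilised oxocarbenium ion at C2 next to a scandium malonate enolate at C3, whose collapse forms C2–C3. The closest known reaction type is the Lewis‑acid‑catalysed hydride‑shift/cyclization of ortho‑benzyloxy benzylidene malonates to 2‑arylchromane‑3,3‑dicarboxylates, together with its enantioselective variants on ortho‑dialkylamino benzylidene malonates under chiral metal or phosphoric acid catalysts. Ring C closes in a 6‑(enolexo)‑endo‑trig mode, the enolate carbon attacking the C2=O1 oxocarbenium bond that lies inside the new ring. C2 is the only new stereocentre: the pybox‑ligated trivalent scandium bound to both ester carbonyls should select one of the two enantiotopic C2 hydrogens (one face of C4), and the helical ion pair should close before rotation about O1–C8a, so the sense of the hydride shift is copied into C2; the descriptor is (2R) here only because C3 outranks the aryl group, the spatial arrangement being that of (2S) in the target. The step needs chemoselectivity for this C–H bond over the prenyl CH2 groups, and for enolate capture over attack of the 2'‑prenyl alkene on the cation. Only C2–H stands 1,5 to C4 and is made hydridic by the para silyloxy group at C4', the C7 acetate keeps ring A from quenching the acceptor, and the tethered enolate sits within bonding distance of C2.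

**Step 13**
Reactants: 16 diallyl (2R)‑7‑acetoxy‑2‑ArB‑6‑(2‑methylbut‑3‑en‑2‑yl)chromane‑3,3‑dicarboxylate
Product: 17 (2S)‑7‑acetoxy‑2‑ArB‑6‑(2‑methylbut‑3‑en‑2‑yl)chromane‑3‑carboxylic acid (C3 epimers)
Conditions: Pd(OAc)2 (5 mol %), PPh3 (20 mol %), HCO2H (4 equiv), Et3N (2 equiv), 1,4‑dioxane, rt then 90 °C
Reagents that add atoms: none
Why: Tsuji‑type palladium‑catalysed deallylation with formate as hydride donor, followed by thermal decarboxylation of the substituted malonic acid, should give the mono‑acid; the acidic buffer avoids a C3 enolate that could expel the O1 aryloxide, so C2 is untouched.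

**Step 14**
Reactants: 17 (2S)‑7‑acetoxy‑2‑ArB‑6‑(2‑methylbut‑3‑en‑2‑yl)chromane‑3‑carboxylic acid (C3 epimers)
Product: 19 (2S)‑2‑ArB‑6‑(2‑methylbut‑3‑en‑2‑yl)chroman‑7‑yl acetate, via Barton ester 18 (not isolated)
Conditions: N‑hydroxypyridine‑2‑thione, DCC, DMAP (cat.), CH2Cl2, 0 °C to rt, dark; then t‑BuSH (excess), THF, visible light, rt
Reagents that add atoms: none
Why: Barton reductive decarboxylation should replace the C3 carboxyl by hydrogen, the secondary C3 radical being quenched by the thiol faster than it can fragment or add to the distant alkenes; both C3 epimers converge and C2 is not involved.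

**Step 15**
Reactants: 19 (2S)‑2‑ArB‑6‑(2‑methylbut‑3‑en‑2‑yl)chroman‑7‑yl acetate
Product: 20 Kazinol E
Conditions: K2CO3, degassed MeOH/THF, 0 °C to rt, argon; AcOH quench
Reagents that add atoms: none
Why: Base‑mediated methanolysis should cleave the aryl acetate and both aryl silyl ethers in one operation; low temperature and a short reaction time keep the 4'‑phenoxide from opening ring C through a quinone methide, so C2 stays (S).

**Compound list**
1 | 2‑bromo‑4,5‑dihydroxybenzaldehyde | O=Cc1cc(O)c(O)cc1Br | starting material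
2 | 4‑(allyloxy)‑2‑bromo‑5‑hydroxybenzaldehyde | O=Cc1cc(O)c(OCC=C)cc1Br | intermediate
3 | 3‑allyl‑2‑bromo‑4,5‑dihydroxybenzaldehyde | O=Cc1cc(O)c(O)c(CC=C)c1Br | intermediate
4 | 3‑allyl‑2‑bromo‑4,5‑bis(tert‑butyldimethylsilyloxy)benzaldehyde | O=Cc1cc(O[Si](C)(C)C(C)(C)C)c(O[Si](C)(C)C(C)(C)C)c(CC=C)c1Br | intermediate
5 | 2‑bromo‑4,5‑bis(tert‑butyldimethylsilyloxy)‑3‑(3‑methylbut‑2‑enyl)benzaldehyde | O=Cc1cc(O[Si](C)(C)C(C)(C)C)c(O[Si](C)(C)C(C)(C)C)c(CC=C(C)C)c1Br | intermediate
6 | 4,5‑bis(tert‑butyldimethylsilyloxy)‑2,3‑bis(3‑methylbut‑2‑enyl)benzaldehyde | O=Cc1cc(O[Si](C)(C)C(C)(C)C)c(O[Si](C)(C)C(C)(C)C)c(CC=C(C)C)c1CC=C(C)C | intermediate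
7 | [4,5‑bis(tert‑butyldimethylsilyloxy)‑2,3‑bis(3‑methylbut‑2‑enyl)phenyl]methanol | OCc1cc(O[Si](C)(C)C(C)(C)C)c(O[Si](C)(C)C(C)(C)C)c(CC=C(C)C)c1CC=C(C)C | intermediate
8 | 2,4‑dihydroxybenzaldehyde | O=Cc1ccc(O)cc1O | starting material
9 | 2‑hydroxy‑4‑(3‑methylbut‑2‑enyloxy)benzaldehyde | O=Cc1ccc(OCC=C(C)C)cc1O | intermediate
10 | 2‑(ArB‑methoxy)‑4‑(3‑methylbut‑2‑enyloxy)benzaldehyde | O=Cc1ccc(OCC=C(C)C)cc1OCc1cc(O[Si](C)(C)C(C)(C)C)c(O[Si](C)(C)C(C)(C)C)c(CC=C(C)C)c1CC=C(C)C | intermediate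
11 | 2‑(ArB‑methoxy)‑4‑hydroxy‑5‑(2‑methylbut‑3‑en‑2‑yl)benzaldehyde | O=Cc1cc(C(C)(C)C=C)c(O)cc1OCc1cc(O[Si](C)(C)C(C)(C)C)c(O[Si](C)(C)C(C)(C)C)c(CC=C(C)C)c1CC=C(C)C | intermediate
12 | diallyl malonate | C=CCOC(=O)CC(=O)OCC=C | starting material
13 | diallyl 2‑{[2‑(ArB‑methoxy)‑4‑hydroxy‑5‑(2‑methylbut‑3‑en‑2‑yl)phenyl]methylidene}malonate | C=CCOC(=O)C(=Cc1cc(C(C)(C)C=C)c(O)cc1OCc1cc(O[Si](C)(C)C(C)(C)C)c(O[Si](C)(C)C(C)(C)C)c(CC=C(C)C)c1CC=C(C)C)C(=O)OCC=C | intermediate
14 | diallyl 2‑{[4‑acetoxy‑2‑(ArB‑methoxy)‑5‑(2‑methylbut‑3‑en‑2‑yl)phenyl]methylidene}malonate | C=CCOC(=O)C(=Cc1cc(C(C)(C)C=C)c(OC(C)=O)cc1OCc1cc(O[Si](C)(C)C(C)(C)C)c(O[Si](C)(C)C(C)(C)C)c(CC=C(C)C)c1CC=C(C)C)C(=O)OCC=C | intermediate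
15 | oxocarbenium malonate zwitterion (drawn without the metal) | C=CCOC(=O)[C-](Cc1cc(C(C)(C)C=C)c(OC(C)=O)cc1[O+]=Cc1cc(O[Si](C)(C)C(C)(C)C)c(O[Si](C)(C)C(C)(C)C)c(CC=C(C)C)c1CC=C(C)C)C(=O)OCC=C | intermediate
16 | diallyl (2R)‑7‑acetoxy‑2‑ArB‑6‑(2‑methylbut‑3‑en‑2‑yl)chromane‑3,3‑dicarboxylate | C=CC(C)(C)c1cc2c(cc1OC(C)=O)O[C@H](c1cc(O[Si](C)(C)C(C)(C)C)c(O[Si](C)(C)C(C)(C)C)c(CC=C(C)C)c1CC=C(C)C)C(C(=O)OCC=C)(C(=O)OCC=C)C2 | intermediate
17 | (2S)‑7‑acetoxy‑2‑ArB‑6‑(2‑methylbut‑3‑en‑2‑yl)chromane‑3‑carboxylic acid, mixture of C3 epimers | C=CC(C)(C)c1cc2c(cc1OC(C)=O)O[C@H](c1cc(O[Si](C)(C)C(C)(C)C)c(O[Si](C)(C)C(C)(C)C)c(CC=C(C)C)c1CC=C(C)C)C(C(=O)O)C2 | intermediate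
18 | Barton ester of 17 (2‑thioxopyridin‑1(2H)‑yl ester) | C=CC(C)(C)c1cc2c(cc1OC(C)=O)O[C@H](c1cc(O[Si](C)(C)C(C)(C)C)c(O[Si](C)(C)C(C)(C)C)c(CC=C(C)C)c1CC=C(C)C)C(C(=O)ON1C=CC=CC1=S)C2 | intermediate
19 | (2S)‑2‑ArB‑6‑(2‑methylbut‑3‑en‑2‑yl)chroman‑7‑yl acetate | C=CC(C)(C)c1cc2c(cc1OC(C)=O)O[C@H](c1cc(O[Si](C)(C)C(C)(C)C)c(O[Si](C)(C)C(C)(C)C)c(CC=C(C)C)c1CC=C(C)C)CC2 | intermediate
20 | Kazinol E, (2S)‑2‑[4,5‑dihydroxy‑2,3‑bis(3‑methylbut‑2‑enyl)phenyl]‑6‑(2‑methylbut‑3‑en‑2‑yl)chroman‑7‑ol | C=CC(C)(C)c1cc2c(cc1O)O[C@H](c1cc(O)c(O)c(CC=C(C)C)c1CC=C(C)C)CC2 | target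

**Step count**
Total: 15 steps. Longest linear sequence: 14 steps (steps 1–6 and 8–15); step 7 prepares the ring A partner.

**Steps most likely to fail**

Step 12 (proposed new method). The chiral catalyst may discriminate poorly between the two enantiotopic C2 hydrogens. The enantiomeric purity may also erode through reversible ionisation of the C2–C3 bond under the Lewis acid, or the oxocarbenium ion may be captured by the neighbouring 2'‑prenyl alkene. The fallback sets out from 14 and uses the known achiral variant: Sc(OTf)3 without ligand in ClCH2CH2Cl should give racemic diallyl 7‑acetoxy‑2‑ArB‑6‑(2‑methylbut‑3‑en‑2‑yl)chromane‑3,3‑dicarboxylate F1. Preparative chromatography on a chiral stationary phase (amylose tris(3,5‑dimethylphenylcarbamate)) then separates the enantiomers, and the (2R)‑enantiomer comes back to the route at 16.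

Step 9. The prenyl group may migrate to C3 instead of C5, or the product may undergo further thermal rearrangement or cyclisation at 190 °C on an advanced intermediate. The fallback sets out from 8 and installs the branched group by cross‑coupling instead of rearrangement. Bromination (Br2, AcOH, rt) should give 5‑bromo‑2,4‑dihydroxybenzaldehyde F2. Selective acetylation of the non‑chelated 4‑OH (Ac2O 1 equiv, pyridine, 0 °C) gives 4‑acetoxy‑5‑bromo‑2‑hydroxybenzaldehyde F3. Mitsunobu etherification with 7 (PPh3, DIAD, THF) gives 4‑acetoxy‑2‑(ArB‑methoxy)‑5‑bromobenzaldehyde F4. A branched‑selective Suzuki–Miyaura coupling with 3‑methylbut‑2‑enylboronic acid pinacol ester (Pd(OAc)2, a dialkylbiarylphosphine chosen for coupling at the tertiary allyl terminus, aqueous K3PO4, THF, 40 °C) installs the 1,1‑dimethylallyl group. The aqueous base also cleaves the aryl acetate, and the fallback comes back to the route at 11.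

Step 5. The prenyl group may transfer through its tertiary terminus, giving the 1,1‑dimethylallyl isomer, or oxidative addition at the doubly ortho‑substituted bromide may be slow. The fallback sets out from 5 and uses organocopper allylation. NaBH4 (MeOH/THF, 0 °C) should give [2‑bromo‑4,5‑bis(tert‑butyldimethylsilyloxy)‑3‑(3‑methylbut‑2‑enyl)phenyl]methanol F5. Treatment with n‑BuLi (2.2 equiv, THF, −78 °C; alkoxide formation, then bromine–lithium exchange), CuBr·SMe2 and prenyl bromide should give the linear prenyl arene, and the fallback comes back to the route at 7.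

**Further compounds**
F1 | step 12 | racemic diallyl 7‑acetoxy‑2‑ArB‑6‑(2‑methylbut‑3‑en‑2‑yl)chromane‑3,3‑dicarboxylate | C=CC(C)(C)c1cc2c(cc1OC(C)=O)OC(c1cc(O[Si](C)(C)C(C)(C)C)c(O[Si](C)(C)C(C)(C)C)c(CC=C(C)C)c1CC=C(C)C)C(C(=O)OCC=C)(C(=O)OCC=C)C2
F2 | step 9 | 5‑bromo‑2,4‑dihydroxybenzaldehyde | O=Cc1cc(Br)c(O)cc1O
F3 | step 9 | 4‑acetoxy‑5‑bromo‑2‑hydroxybenzaldehyde | CC(=O)Oc1cc(O)c(C=O)cc1Br
F4 | step 9 | 4‑acetoxy‑2‑(ArB‑methoxy)‑5‑bromobenzaldehyde | CC(=O)Oc1cc(OCc2cc(O[Si](C)(C)C(C)(C)C)c(O[Si](C)(C)C(C)(C)C)c(CC=C(C)C)c2CC=C(C)C)c(C=O)cc1Br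
F5 | step 5 | [2‑bromo‑4,5‑bis(tert‑butyldimethylsilyloxy)‑3‑(3‑methylbut‑2‑enyl)phenyl]methanol | OCc1cc(O[Si](C)(C)C(C)(C)C)c(O[Si](C)(C)C(C)(C)C)c(CC=C(C)C)c1Br
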